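## Structural features

Petalostemumol G is 3,5,7,3',4'-pentahydroxyflavone (the quercetin skeleton) with three 3-methylbut-2-enyl (prenyl) groups on carbon: one at C8 of ring A and two at C2' and C6' of ring B. Ring A (C4a, C5–C8, C8a) is fused along C4a–C8a to the γ-pyrone ring C (O1, C2, C3, C4), and the catechol ring B hangs on the C2–C1' bond, which is flanked by both ring-B prenyl groups on one side and by O1 and the 3-OH on the other. There is no stereocentre, so no centres stand next to each other and nothing has to be set or preserved; the crowded C2–C1' axis is not a defined stereo-element. The fragile parts are the three trisubstituted alkenes, the oxidisable catechol and the enolic 3-OH: acid adds the neighbouring phenols to the alkenes (O7 to the C8 prenyl, O3' to the C2' prenyl), and the benzylic–allylic CH2 groups are open to hydride-abstracting oxidants and to hydrogenation. The real difficulty is regiochemical: three C-prenyl groups must each reach one defined carbon, two of them on either side of the hindered ring-B junction, and every later step must spare them. The key step uses the oxygenation pattern of ring A: oxygens on the alternate carbons C5, C7 and C8a and the acyl carbon C4 on C4a are the pattern of a linear 3,5,7-trioxo ester, so the C4a–C8a bond can be made by intramolecular Claisen condensation of such a chain, kept masked as a 4-hydroxy-2-pyrone until then.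

## Logic of the disconnections

29 ⇒ 28. The three aryl O–CH2OMe bonds at O7, O3' and O4' are cut last. These phenols must be masked against amide bases, methoxide, Mitsunobu and oxidation conditions, and MOM ethers tolerate all of them. Nothing is gained in skeleton; the gain is that the only acidic operation on the full triprenyl system is the final one. The demand is an acid mild enough not to add O7 or O3' to the adjacent prenyl alkene.

28 ⇒ 27 ⇒ 26. The C2=C3 unsaturation and the enolic O3–H are traced to the C3 carbinol of 27, and this to the O3–THP acetal of 26. The double bond thus comes from an α-ketol oxidation followed by tautomerisation, not from a quinone dehydrogenation of a flavanone: a hydride abstractor would also attack the three benzylic–allylic CH2 groups on alkoxy-activated rings. The demand is that O3 can be unmasked beside aryl MOM ethers. O3 is therefore carried from the start as a THP acetal; a MOM ether on sp3 C3 would be the last acetal to cleave, not the first.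

26 ⇒ 24 ⇒ 22 + 23. The C8–CH2 bond is cut and traced to the O5–CH2 bond of 24. C8 is para to O5, the ortho carbon C6 is reached first and is squeezed between C5=O and the O7 substituent, and the O5/C4=O pair is a chelating site for a lanthanide catalyst. This avoids electrophilic prenylation of a phloroglucinol, which would give C6, C8 and O mixtures. The demands are an O5 alkylation without base (22 is a flavanone, and base opens ring C) and an O7 substituent, so 22 ⇒ 21 cuts the O7–MOM bond.

21 ⇒ 20. The O1–C2 bond is cut; forward it is an oxa-Michael addition. Ring A of 20 is symmetric, so either ortho hydroxyl gives the same flavanone and no 6-versus-8 question arises. The demand is addition to a β-carbon screened by two ortho prenyl groups, helped by the strong preference of 2',6'-dihydroxychalcones for the closed form.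

20 ⇒ 18. The C4a–C8a bond of ring A is cut (key step). This removes ring A as an aromatic substitution problem altogether and reduces it to a pyrone with a side chain. The forward step must fold by Claisen and not by aldol condensation, and the enone, the THP enol acetal and the prenyl groups must survive methoxide.

18 ⇒ 16 + 17. The C4–C4a bond is cut between the pyrone methyl carbon and the acyl carbon. The cut is convergent: 17 is the complete C6 polyketide unit and 16 carries ring B, C2, C3, C4 and O3. The demand is acylation of a dianion by an ester that cannot enolise and that is attacked 1,2 and not 1,4.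

16 ⇒ 14 ⇒ 11 + 13, and 13 ⇒ 12. The C2=C3 bond of the cinnamate is cut through the aldol carbinol 14 to aldehyde 11 and the O-protected glycolate 13, whose O3–THP bond comes from 12. O3 is thereby present from the beginning and no later C3 oxygenation is needed. The demand is addition to a di-ortho-substituted aldehyde and a forced β-elimination.

11 ⇒ 10 ⇒ 8 ⇒ 6 + 7. After the O3'–MOM bond, the C6'–CH2 bond is cut and traced to the O3'–CH2 bond of 8. C6' is para to O3', and both ortho carbons (C2' with its prenyl group, C4' with OMOM) are blocked, so the allyl unit is forced round to C6' and arrives uninverted after two shifts. The demand is a high-temperature shift on a molecule with a formyl group and a MOM ether.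

6 ⇒ 4 ⇒ 2 + 3, and 2 ⇒ 1. The C2'–CH2 bond is cut and traced to the O3'–C(tertiary) bond of the 1,1-dimethylallyl ether 5, made from the propargyl ether 4. A single [3,3] shift inverts the allyl unit, so only the tertiary ether delivers a normal prenyl group to the ortho carbon; a plain O-prenyl ether would deliver the reverse isomer. With C4' blocked the shift can end only at C2'. The O4'–MOM bond of 2 rests on the higher acidity of the hydroxyl para to the formyl group of 1.

## Other disconnections considered

Alternative 1: The cut is through C1'–C2' and C5'–C6', so ring B is built on a finished chromone. In the forward step the 2-alkynylchromone A2 (its alkyne carbons become C1' and C6') is heated with the 1-prenyl-2,3-bis(silyloxy)butadiene A3 (C2'–C5'), and the 1,4-cyclohexadiene is dehydrogenated to the protected target A1.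
- In favour: all six ring-B substituents are set by one cycloaddition, and neither a condensation on a hindered aldehyde nor a hindered oxa-Michael closure is needed. On the crowded C2–C1' junction this is the better plan. The catechol arrives as silyl ethers that fluoride removes, which is gentler on prenyl/phenol pairs than acid, although A1 still carries three MOM groups.
- Against: the dienophile is an internal alkyne activated only vinylogously through the chromone, and its skipped enyne CH2 could isomerise to an allene at the temperature required. A3 is a hydrolytically labile bis(silyl enol ether) that needs Z geometry and an unsymmetrical 1,2-diketone precursor. Regiocontrol rests on the small bias of one alkyl group, because the two silyloxy groups oppose each other. A quinone oxidant in the same pot would meet the benzylic–allylic CH2 problem; a milder oxidant would probably do.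
- Comparison: structurally ring B is better served; mechanistically a thermal cycloaddition of weakly matched partners is less secure than a chelate-controlled Claisen condensation of a known substrate class. In step economy there is no gain, because A2 must already carry O3 and the C8 prenyl group, so the ring A and ring C work is not saved.

Alternative 2: The cut is at C8–CH2 and C6'–CH2 with the flavonol skeleton intact, tracing the material to quercetin A6. In the forward step the 5,3'-bis-O-prenyl ether A5 is heated with Eu(fod)3 so that each allyl unit passes from oxygen to the ortho carbon and on to the para carbon, giving A4.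
- In favour: A6 supplies the whole C15 skeleton and all five oxygens, and its hydroxyl reactivity order (7, 4' and 3 before 3' and 5) fits the protection pattern. The sequence would be roughly half as long as the chosen one, so step economy is clearly better. The ring-A half is the same shift as step 15 here and is its equal.
- Against: the C2' prenyl group must be in place before A5 exists, which means a tertiary-allyl ether and ortho-Claisen sequence on O3' of the flavonol and then a second alkylation of O3'. The ring-B ether has no carbonyl for the lanthanide to chelate and its para terminus C6' lies next to the chromone, so it would need far higher temperature than ring A. One pot would have to serve two different rearrangements, with loss of the allyl group and closure of the freed 3'-OH onto the C2' prenyl as likely side paths.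
- Comparison: the O3' relay logic is the same as in steps 2–5 here, but it is run on an advanced flavonol and not on a simple benzaldehyde, where a poor outcome costs little. Mechanistically it is equal on ring A and weaker on ring B.

Alternative 3: The cut is at C4–C4a, with ring A as an aryl nucleophile and C4 as an ester. In the forward step, iodine–magnesium exchange on the β-aryloxycinnamate A8 with iPrMgCl·LiCl gives an arylmagnesium that attacks the cis ester and closes ring C to the 3-deoxyflavone A7.
- In favour: ring C forms at the flavone oxidation level in one low-temperature anionic step that tolerates prenyl and MOM groups. On this point it is better than the chosen plan, which needs steps 16 and 17 for the C2=C3 bond. The ring closure itself is at least as reliable as an oxa-Michael addition.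
- Against: A7 lacks O3, so C3 must be hydroxylated on a triprenyl flavone where epoxidising reagents are excluded. Ring A must be prepared as a hexasubstituted benzene with iodine, one prenyl group and differentiated oxygens, which brings back the 6-versus-8 problem that the symmetric ring A of the chosen plan avoids. A8 requires O-vinylation of a di-ortho-substituted phenol by a hindered arylpropiolate, and only the isomer with ester cis to aryloxy can cyclise.
- Comparison: the difficulty is moved from ring C into ring A and O3, and once C3 hydroxylation and deprotection are added the step count is about equal.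

Key step: step 11

Remark: Ar = 3,4-bis(methoxymethoxy)-2,6-bis(3-methylbut-2-en-1-yl)phenyl. Enolates, phenoxides, metal chelates and keto–enol tautomers are counted with their parent numbered compound.

Remark: THP-bearing compounds (13–16, 18–22, 24–26) are epimer mixtures at the acetal carbon; 14, 15, 21, 22 and 24–27 are also racemic diastereomer mixtures at their two adjacent sp3 carbons, and 9 is racemic. These centres are written without stereodescriptors, no control is attempted, and all are gone after step 17.

Remark on design: the skeletons of the key-step precursor 18 and product 20 are kept; O3 is carried as a THP enol acetal instead of a MOM ether, and ring C is later dehydrogenated by α-ketol oxidation instead of a quinone. Compound 18 is a carboxylic-acid-strength acid and should be handled at pH 5 or above and not stored in alcohols.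

Step 1
Reactants: 1 3,4-dihydroxybenzaldehyde
Product: 2 3-hydroxy-4-(methoxymethoxy)benzaldehyde
Conditions: MOMCl (1.0 equiv), K2CO3 (1.05 equiv), acetone, 0 → 20 °C
Reagents that add atoms: chloromethyl methyl ether, COCCl
Why: The 4-OH, para to the formyl group, is the more acidic phenol, so one equivalent of carbonate should form mainly its phenoxide and Williamson-type alkylation should occur there; the minor 3-O and bis ethers are removed at this cheap stage.

Step 2
Reactants: 2 3-hydroxy-4-(methoxymethoxy)benzaldehyde; 3 3-chloro-3-methylbut-1-yne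
Product: 4 4-(methoxymethoxy)-3-[(2-methylbut-3-yn-2-yl)oxy]benzaldehyde
Conditions: DBU, CuCl2 (1 mol %), MeCN, 0 → 20 °C
Reagents that add atoms: none
Why: Copper-catalysed O-alkylation of a phenol by a tertiary propargylic chloride (through a copper allenylidene-type electrophile) is the standard entry to aryl 1,1-dimethylpropargyl ethers, which direct SN2 substitution cannot give.

Step 3
Reactants: 4 4-(methoxymethoxy)-3-[(2-methylbut-3-yn-2-yl)oxy]benzaldehyde
Product: 6 3-hydroxy-4-(methoxymethoxy)-2-(3-methylbut-2-en-1-yl)benzaldehyde, via 1,1-dimethylallyl ether 5 (not isolated)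
Conditions: H2 (1 atm), Pd/CaCO3–Pb(OAc)2, quinoline, EtOAc, 20 °C; filter; PhMe, 110 °C
Reagents that add atoms: none
Why: Semi-hydrogenation over lead-poisoned palladium stops at alkene 5 and spares the formyl group; the aromatic Claisen [3,3] rearrangement of this tertiary allyl ether then runs at modest temperature, can end productively only at C2 because C4 carries OMOM, and its allylic inversion turns the 1,1-dimethylallyl unit into a normal prenyl group.

Step 4
Reactants: 6 3-hydroxy-4-(methoxymethoxy)-2-(3-methylbut-2-en-1-yl)benzaldehyde; 7 1-bromo-3-methylbut-2-ene (prenyl bromide)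
Product: 8 4-(methoxymethoxy)-2-(3-methylbut-2-en-1-yl)-3-[(3-methylbut-2-en-1-yl)oxy]benzaldehyde
Conditions: K2CO3, DMF, 20 °C
Reagents that add atoms: none
Why: Williamson etherification (SN2) of the flanked phenoxide with a primary allylic bromide; the dipolar aprotic solvent favours O- over C-alkylation.

Step 5
Reactants: 8 4-(methoxymethoxy)-2-(3-methylbut-2-en-1-yl)-3-[(3-methylbut-2-en-1-yl)oxy]benzaldehyde
Product: 10 3-hydroxy-4-(methoxymethoxy)-2,6-bis(3-methylbut-2-en-1-yl)benzaldehyde, via C2 ortho-dienone 9 (not isolated)
Conditions: PhNEt2, 195 °C, sealed tube, Ar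
Reagents that add atoms: none
Why: Both carbons ortho to the ether oxygen are substituted, so the Claisen [3,3] shift gives a blocked dienone such as 9 that cannot enolise and passes the newly arrived tertiary allyl unit on by a Cope [3,3] shift through its unsubstituted terminus to C6 (para), where enolisation is possible. Two allylic inversions return a normal prenyl group, and the basic amine solvent suppresses acid-catalysed chroman formation.

Step 6
Reactants: 10 3-hydroxy-4-(methoxymethoxy)-2,6-bis(3-methylbut-2-en-1-yl)benzaldehyde
Product: 11 3,4-bis(methoxymethoxy)-2,6-bis(3-methylbut-2-en-1-yl)benzaldehyde (ArCHO)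
Conditions: MOMCl, iPr2NEt, CH2Cl2, 0 → 40 °C
Reagents that add atoms: chloromethyl methyl ether, COCCl
Why: Standard MOM ether formation; the small electrophile tolerates the flanked phenol, and the amine keeps the medium non-acidic for the existing acetal and the alkenes.

Step 7
Reactants: 12 methyl glycolate
Product: 13 methyl 2-(oxan-2-yloxy)acetate
Conditions: 3,4-dihydro-2H-pyran, PPTS (cat.), CH2Cl2, 20 °C
Reagents that add atoms: 3,4-dihydro-2H-pyran, C1=COCCC1
Why: Acid-catalysed addition of the alcohol to the enol ether (tetrahydropyranylation); THP is chosen for O3 because it is stable to the bases ahead and can later be removed with PPTS beside aryl MOM ethers.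

Step 8
Reactants: 13 methyl 2-(oxan-2-yloxy)acetate; 11 3,4-bis(methoxymethoxy)-2,6-bis(3-methylbut-2-en-1-yl)benzaldehyde
Product: 14 methyl 3-Ar-3-hydroxy-2-(oxan-2-yloxy)propanoate (mixture of diastereomers)
Conditions: LiN(iPr)2, THF, −78 °C; then 11, −78 °C; aq. NH4Cl
Reagents that add atoms: none
Why: Directed aldol addition of the lithium enolate of the α-alkoxy ester to a non-enolisable, di-ortho-substituted aldehyde at low temperature; the two new centres are formed without control on purpose, because step 9 removes both.

Step 9
Reactants: 14 methyl 3-Ar-3-hydroxy-2-(oxan-2-yloxy)propanoate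
Product: 16 methyl (2Z)-3-Ar-2-(oxan-2-yloxy)prop-2-enoate, via mesylate 15 (not isolated)
Conditions: MsCl, Et3N, CH2Cl2, 0 °C; then DBU, 20 → 40 °C
Reagents that add atoms: none
Why: Mesylation of the benzylic alcohol and base-induced β-elimination through the ester enolate (E1cB) give the trisubstituted enol acetal; the isomer with aryl trans to the ester (Z) is the less strained and should dominate, and the geometry is erased anyway when ring C closes.

Step 10
Reactants: 16 methyl (2Z)-3-Ar-2-(oxan-2-yloxy)prop-2-enoate; 17 4-hydroxy-6-methyl-2H-pyran-2-one (triacetic acid lactone)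
Product: 18 4-hydroxy-6-[(3Z)-4-Ar-3-(oxan-2-yloxy)-2-oxobut-3-en-1-yl]-2H-pyran-2-one
Conditions: 17 (3 equiv), LiN(iPr)2 (6 equiv), THF, −78 → −20 °C; then 16, −78 → 0 °C; aq. NH4Cl/NaH2PO4 (pH 5), 0 °C
Reagents that add atoms: none
Why: Claisen-type C-acylation of the dianion of 17, which reacts at the 6-methyl carbon; ester 16 has no α-hydrogen and a screened, donor-substituted β-carbon, so enolisation and 1,4-addition are not expected, and the excess dianion covers deprotonation of the acidic product.

Step 11
Reactants: 18 4-hydroxy-6-[(3Z)-4-Ar-3-(oxan-2-yloxy)-2-oxobut-3-en-1-yl]-2H-pyran-2-one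
Product: 20 (2Z)-3-Ar-2-(oxan-2-yloxy)-1-(2,4,6-trihydroxyphenyl)prop-2-en-1-one, via trioxo ester 19 (not isolated)
Conditions: Mg(OMe)2 (8 equiv), MeOH, 65 °C, Ar; aq. NH4Cl, 0 °C
Reagents that add atoms: none
Why: Methoxide adds to the lactone carbonyl of the magnesium pyronate and opens it to the magnesium chelate of the methyl 3,5,7-trioxo ester 19. The C6 methylene of 19 (the future C4a), flanked by two ketones, attacks the ester carbonyl (the future C8a) in a 6-exo-trig Claisen (Dieckmann-type) condensation, methoxide leaves, and triple enolisation of the cyclohexane-1,3,5-trione gives the aromatic acylphloroglucinol irreversibly. The closest known reaction type is the magnesium methoxide recyclisation of 6-(2-oxoalkyl)-4-hydroxy-2-pyrones and of 3,5,7-trioxo esters to acylphloroglucinols. No stereocentre is formed. The selectivity needed is Claisen folding (C6 onto C1 of 19) over the aldol folding (C2 onto the C7 ketone) that would give a resorcylate: chelation of divalent magnesium to the C5/C7 diketone lowers the electrophilicity of C7, the ester terminus stays electrophilic in anhydrous methanol, and C7 is also cross-conjugated with the OTHP donor and screened by the 2,6-diprenylaryl group. The same chelation and screening should hold back methoxide conjugate addition and retro-Claisen cleavage, and the MOM, THP and prenyl groups are inert to methoxide. Any 20 that already closes to 21 in the flask is carried into step 12.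

Step 12
Reactants: 20 (2Z)-3-Ar-2-(oxan-2-yloxy)-1-(2,4,6-trihydroxyphenyl)prop-2-en-1-one
Product: 21 2-Ar-5,7-dihydroxy-3-(oxan-2-yloxy)-2,3-dihydro-4H-chromen-4-one
Conditions: NaOAc, EtOH, 78 °C
Reagents that add atoms: none
Why: 6-endo-trig oxa-Michael addition of a 2'-phenoxide to the enone; 2',6'-dihydroxychalcones strongly favour the flavanone, and either ortho hydroxyl can close because ring A is symmetric. The new C2 and C3 centres (2,3-trans expected after equilibration) need no control because step 17 removes them.

Step 13
Reactants: 21 2-Ar-5,7-dihydroxy-3-(oxan-2-yloxy)-2,3-dihydro-4H-chromen-4-one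
Product: 22 2-Ar-5-hydroxy-7-(methoxymethoxy)-3-(oxan-2-yloxy)-2,3-dihydro-4H-chromen-4-one
Conditions: MOMCl (1.1 equiv), iPr2NEt, CH2Cl2, 0 °C
Reagents that add atoms: chloromethyl methyl ether, COCCl
Why: The 7-OH is the free and more acidic phenol, whereas the 5-OH is held in a hydrogen bond to the C4 carbonyl, so one equivalent of MOMCl with a hindered amine should etherify O7 only; the mild base avoids retro-Michael opening of ring C.

Step 14
Reactants: 22 2-Ar-5-hydroxy-7-(methoxymethoxy)-3-(oxan-2-yloxy)-2,3-dihydro-4H-chromen-4-one; 23 3-methylbut-2-en-1-ol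
Product: 24 2-Ar-7-(methoxymethoxy)-5-[(3-methylbut-2-en-1-yl)oxy]-3-(oxan-2-yloxy)-2,3-dihydro-4H-chromen-4-one
Conditions: PPh3, DIAD, THF, 0 → 20 °C
Reagents that add atoms: none
Why: Mitsunobu etherification of the chelated 5-OH with the primary allylic alcohol under neutral conditions; it is preferred to carbonate and prenyl bromide because basic alkylation of 5-hydroxyflavanones opens ring C to the chalcone.

Step 15
Reactants: 24 2-Ar-7-(methoxymethoxy)-5-[(3-methylbut-2-en-1-yl)oxy]-3-(oxan-2-yloxy)-2,3-dihydro-4H-chromen-4-one
Product: 26 2-Ar-5-hydroxy-7-(methoxymethoxy)-8-(3-methylbut-2-en-1-yl)-3-(oxan-2-yloxy)-2,3-dihydro-4H-chromen-4-one, via C6 ortho-dienone 25 (not isolated)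
Conditions: Eu(fod)3 (10 mol %), NaHCO3, PhCl, 85 °C
Reagents that add atoms: none
Why: The oxophilic trivalent europium complex chelates O5 and the C4 carbonyl and accelerates the aromatic Claisen [3,3] shift to C6; dienone 25, crowded between C5=O and the C7 OMOM group, should pass the allyl unit on to C8 by a Cope [3,3] shift before it enolises, which returns a normal prenyl group. This domino para-Claisen–Cope shift is established for 5-O-prenyl flavonoids with a protected 7-oxygen.

Step 16
Reactants: 26 2-Ar-5-hydroxy-7-(methoxymethoxy)-8-(3-methylbut-2-en-1-yl)-3-(oxan-2-yloxy)-2,3-dihydro-4H-chromen-4-one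
Product: 27 2-Ar-3,5-dihydroxy-7-(methoxymethoxy)-8-(3-methylbut-2-en-1-yl)-2,3-dihydro-4H-chromen-4-one
Conditions: PPTS (0.2 equiv), MeOH, 20 °C
Reagents that add atoms: none
Why: Acid-catalysed transacetalisation to methanol removes the alkyl THP acetal much faster than aryl MOM ethers are attacked, and PPTS is too weak an acid to protonate the prenyl alkenes.

Step 17
Reactants: 27 2-Ar-3,5-dihydroxy-7-(methoxymethoxy)-8-(3-methylbut-2-en-1-yl)-2,3-dihydro-4H-chromen-4-one
Product: 28 2-Ar-3,5-dihydroxy-7-(methoxymethoxy)-8-(3-methylbut-2-en-1-yl)-4H-chromen-4-one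
Conditions: Dess–Martin periodinane (1.1 equiv), pyridine, CH2Cl2, 0 → 20 °C
Reagents that add atoms: none
Why: Dess–Martin oxidation of the α-ketol gives the 3,4-dione, which tautomerises through C2–H to the aromatic 3-hydroxy-γ-pyrone; the buffered periodinane leaves prenyl alkenes, MOM ethers and the chelated 5-OH alone, and the C2 and C3 centres vanish.

Step 18
Reactants: 28 2-Ar-3,5-dihydroxy-7-(methoxymethoxy)-8-(3-methylbut-2-en-1-yl)-4H-chromen-4-one
Product: 29 petalostemumol G
Conditions: 3 M aq. HCl, MeOH, 40 °C, short time; NaHCO3 quench
Reagents that add atoms: none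
Why: Acid-catalysed acetal exchange of the three aryl MOM ethers with methanol, a standard end-game for prenylated flavonoids; low acid strength and short exposure are meant to keep the freed phenols from adding to the neighbouring alkenes.

Compound list

1 | 3,4-dihydroxybenzaldehyde | O=Cc1ccc(O)c(O)c1 | starting material
2 | 3-hydroxy-4-(methoxymethoxy)benzaldehyde | COCOc1ccc(C=O)cc1O | intermediate
3 | 3-chloro-3-methylbut-1-yne | C#CC(C)(C)Cl | starting material
4 | 4-(methoxymethoxy)-3-[(2-methylbut-3-yn-2-yl)oxy]benzaldehyde | COCOc1ccc(C=O)cc1OC(C)(C)C#C | intermediate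
5 | 4-(methoxymethoxy)-3-[(2-methylbut-3-en-2-yl)oxy]benzaldehyde (not isolated) | COCOc1ccc(C=O)cc1OC(C)(C)C=C | intermediate
6 | 3-hydroxy-4-(methoxymethoxy)-2-(3-methylbut-2-en-1-yl)benzaldehyde | COCOc1ccc(C=O)c(CC=C(C)C)c1O | intermediate
7 | 1-bromo-3-methylbut-2-ene (prenyl bromide) | CC(C)=CCBr | starting material
8 | 4-(methoxymethoxy)-2-(3-methylbut-2-en-1-yl)-3-[(3-methylbut-2-en-1-yl)oxy]benzaldehyde | COCOc1ccc(C=O)c(CC=C(C)C)c1OCC=C(C)C | intermediate
9 | 4-(methoxymethoxy)-6-(2-methylbut-3-en-2-yl)-6-(3-methylbut-2-en-1-yl)-5-oxocyclohexa-1,3-diene-1-carbaldehyde (racemic, not isolated) | O=CC1=CC=C(OCOC)C(=O)C1(CC=C(C)C)C(C)(C)C=C | intermediate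
10 | 3-hydroxy-4-(methoxymethoxy)-2,6-bis(3-methylbut-2-en-1-yl)benzaldehyde | COCOc1cc(CC=C(C)C)c(C=O)c(CC=C(C)C)c1O | intermediate
11 | 3,4-bis(methoxymethoxy)-2,6-bis(3-methylbut-2-en-1-yl)benzaldehyde (ArCHO) | COCOc1cc(CC=C(C)C)c(C=O)c(CC=C(C)C)c1OCOC | intermediate
12 | methyl glycolate | COC(=O)CO | starting material
13 | methyl 2-(oxan-2-yloxy)acetate (racemic) | COC(=O)COC1CCCCO1 | intermediate
14 | methyl 3-Ar-3-hydroxy-2-(oxan-2-yloxy)propanoate (diastereomer mixture) | COC(=O)C(OC1CCCCO1)C(O)c1c(CC=C(C)C)cc(OCOC)c(OCOC)c1CC=C(C)C | intermediate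
15 | methyl 3-Ar-3-(methylsulfonyloxy)-2-(oxan-2-yloxy)propanoate (diastereomer mixture, not isolated) | COC(=O)C(OC1CCCCO1)C(OS(C)(=O)=O)c1c(CC=C(C)C)cc(OCOC)c(OCOC)c1CC=C(C)C | intermediate
16 | methyl (2Z)-3-Ar-2-(oxan-2-yloxy)prop-2-enoate | COC(=O)/C(OC1CCCCO1)=C/c1c(CC=C(C)C)cc(OCOC)c(OCOC)c1CC=C(C)C | intermediate
17 | 4-hydroxy-6-methyl-2H-pyran-2-one (triacetic acid lactone) | Cc1cc(O)cc(=O)o1 | starting material
18 | 4-hydroxy-6-[(3Z)-4-Ar-3-(oxan-2-yloxy)-2-oxobut-3-en-1-yl]-2H-pyran-2-one | O=c1cc(O)cc(CC(=O)/C(OC2CCCCO2)=C/c2c(CC=C(C)C)cc(OCOC)c(OCOC)c2CC=C(C)C)o1 | intermediate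
19 | methyl (8Z)-9-Ar-8-(oxan-2-yloxy)-3,5,7-trioxonon-8-enoate (as magnesium chelate, not isolated) | COC(=O)CC(=O)CC(=O)CC(=O)/C(OC1CCCCO1)=C/c1c(CC=C(C)C)cc(OCOC)c(OCOC)c1CC=C(C)C | intermediate
20 | (2Z)-3-Ar-2-(oxan-2-yloxy)-1-(2,4,6-trihydroxyphenyl)prop-2-en-1-one | O=C(/C(OC1CCCCO1)=C/c1c(CC=C(C)C)cc(OCOC)c(OCOC)c1CC=C(C)C)c1c(O)cc(O)cc1O | intermediate
21 | 2-Ar-5,7-dihydroxy-3-(oxan-2-yloxy)-2,3-dihydro-4H-chromen-4-one (racemic, mainly 2,3-trans) | O=C1c2c(O)cc(O)cc2OC(c2c(CC=C(C)C)cc(OCOC)c(OCOC)c2CC=C(C)C)C1OC1CCCCO1 | intermediate
22 | 2-Ar-5-hydroxy-7-(methoxymethoxy)-3-(oxan-2-yloxy)-2,3-dihydro-4H-chromen-4-one | O=C1c2c(O)cc(OCOC)cc2OC(c2c(CC=C(C)C)cc(OCOC)c(OCOC)c2CC=C(C)C)C1OC1CCCCO1 | intermediate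
23 | 3-methylbut-2-en-1-ol | CC(C)=CCO | starting material
24 | 2-Ar-7-(methoxymethoxy)-5-[(3-methylbut-2-en-1-yl)oxy]-3-(oxan-2-yloxy)-2,3-dihydro-4H-chromen-4-one | O=C1c2c(OCC=C(C)C)cc(OCOC)cc2OC(c2c(CC=C(C)C)cc(OCOC)c(OCOC)c2CC=C(C)C)C1OC1CCCCO1 | intermediate
25 | 2-Ar-7-(methoxymethoxy)-6-(2-methylbut-3-en-2-yl)-3-(oxan-2-yloxy)-2,3-dihydro-6H-chromene-4,5-dione (not isolated) | O=C1C2=C(OC(c3c(CC=C(C)C)cc(OCOC)c(OCOC)c3CC=C(C)C)C1OC1CCCCO1)C=C(OCOC)C(C(C)(C)C=C)C2=O | intermediate
26 | 2-Ar-5-hydroxy-7-(methoxymethoxy)-8-(3-methylbut-2-en-1-yl)-3-(oxan-2-yloxy)-2,3-dihydro-4H-chromen-4-one | O=C1c2c(O)cc(OCOC)c(CC=C(C)C)c2OC(c2c(CC=C(C)C)cc(OCOC)c(OCOC)c2CC=C(C)C)C1OC1CCCCO1 | intermediate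
27 | 2-Ar-3,5-dihydroxy-7-(methoxymethoxy)-8-(3-methylbut-2-en-1-yl)-2,3-dihydro-4H-chromen-4-one (racemic, mainly 2,3-trans) | O=C1c2c(O)cc(OCOC)c(CC=C(C)C)c2OC(c2c(CC=C(C)C)cc(OCOC)c(OCOC)c2CC=C(C)C)C1O | intermediate
28 | 2-Ar-3,5-dihydroxy-7-(methoxymethoxy)-8-(3-methylbut-2-en-1-yl)-4H-chromen-4-one | O=c1c(O)c(-c2c(CC=C(C)C)cc(OCOC)c(OCOC)c2CC=C(C)C)oc2c(CC=C(C)C)c(OCOC)cc(O)c12 | intermediate
29 | petalostemumol G, 2-[3,4-dihydroxy-2,6-bis(3-methylbut-2-en-1-yl)phenyl]-3,5,7-trihydroxy-8-(3-methylbut-2-en-1-yl)-4H-chromen-4-one | CC(C)=CCc1cc(O)c(O)c(CC=C(C)C)c1-c1oc2c(CC=C(C)C)c(O)cc(O)c2c(=O)c1O | target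

Total number of steps: 18. Longest linear sequence: 17 steps (steps 1–6 and 8–18, from 1 to 29); step 7 is a one-step side branch.

Least certain steps

Step 11 (key step). Most likely failure: slow opening of the doubly deprotonated pyronate. On prolonged heating methoxide could then cleave the side-chain β-diketone (retro-Claisen loss of the cinnamoyl unit), or the chain could fold by aldol closure onto C7 before the Claisen closure. Fallback: avoid the lactone opening altogether. Methanolysis of 17 with Mg(OMe)2 gives methyl 3,5-dioxohexanoate F1; its trianion (LiN(iPr)2, 3 equiv, THF) is acylated at the terminal methyl carbon by 16. This gives the open-chain ester 19 directly, which can be folded with Mg(OMe)2 in methanol at or below 20 °C, so that the chain sees base only briefly. The fallback sets out from 17 and 16 and returns to the route at 19, one operation before 20.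

Step 10. Most likely failure: sluggish attack on the hindered, donor-substituted ester carbonyl, so that proton exchange between the dianion and the acidic product, or conjugate addition, takes over and conversion stalls. Fallback: raise the electrophile to the aldehyde level. From 16, reduction with iBu2AlH gives allylic alcohol F2 and MnO2 gives enal F3. The dianion of 17 adds 1,2 to F3 to give carbinol F4; no acidic ketone forms in the flask, so one equivalent of dianion suffices. Oxidation of the allylic alcohol of F4 (MnO2 or Dess–Martin periodinane) returns to the route at 18.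

Step 5. Most likely failure: fragmentation of the allyl ether back to 6, or thermal closure of the phenol of 10 onto its C2 prenyl group, at the temperature the double shift needs. Fallback: replace both O-to-C shifts by cross-coupling. From 2, double bromination ortho and para to the free phenol (NBS, MeCN, 0 °C) gives 2,6-dibromo-3-hydroxy-4-(methoxymethoxy)benzaldehyde F5, and MOM protection gives 2,6-dibromo-3,4-bis(methoxymethoxy)benzaldehyde F6. A double Stille coupling with tributyl(3-methylbut-2-en-1-yl)stannane (Pd(PPh3)4, CsF, DMF, 90 °C), which normally couples through the unsubstituted allyl terminus and does not add to the formyl group, returns to the route at 11.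

Step 15. Most likely failure: enolisation of dienone 25 before the Cope shift, which would leave the allyl unit inverted on C6 instead of normal on C8. Fallback: deliver the prenyl group from O7 by a single ortho shift. From 21, copper-catalysed alkylation of the free 7-OH with 3 (DBU, CuCl2 cat.) gives 7-O-(1,1-dimethylpropargyl) ether F7, and semi-hydrogenation over Pd/CaCO3–Pb(OAc)2 gives 7-O-(1,1-dimethylallyl) ether F8. Gentle heating (PhMe, 110 °C) effects an ortho-Claisen shift, which in chelated 5-hydroxy flavonoids favours C8 over C6, to give 8-prenyl-5,7-diol F9. Selective 7-O-MOM protection as in step 13 returns to the route at 26.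

Step 18. Most likely failure: acid-catalysed addition of the freed 7-OH or 3'-OH to the neighbouring prenyl alkene (chroman formation) competing with acetal cleavage. Fallback: cleave the acetals without a protic acid. From 28, Me2BBr in CH2Cl2 at −78 °C (bromide-assisted Lewis acid cleavage) followed by aqueous NaHCO3 leads directly to 29; no new compound is made (F0).

Further compounds

F1 | step 11 | methyl 3,5-dioxohexanoate | COC(=O)CC(=O)CC(C)=O
F2 | step 10 | (2Z)-3-Ar-2-(oxan-2-yloxy)prop-2-en-1-ol | OC/C(OC1CCCCO1)=C/c1c(CC=C(C)C)cc(OCOC)c(OCOC)c1CC=C(C)C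
F3 | step 10 | (2Z)-3-Ar-2-(oxan-2-yloxy)prop-2-enal | O=C/C(OC1CCCCO1)=C/c1c(CC=C(C)C)cc(OCOC)c(OCOC)c1CC=C(C)C
F4 | step 10 | 4-hydroxy-6-[(3Z)-4-Ar-2-hydroxy-3-(oxan-2-yloxy)but-3-en-1-yl]-2H-pyran-2-one | O=c1cc(O)cc(CC(O)/C(OC2CCCCO2)=C/c2c(CC=C(C)C)cc(OCOC)c(OCOC)c2CC=C(C)C)o1
F5 | step 5 | 2,6-dibromo-3-hydroxy-4-(methoxymethoxy)benzaldehyde | COCOc1cc(Br)c(C=O)c(Br)c1O
F6 | step 5 | 2,6-dibromo-3,4-bis(methoxymethoxy)benzaldehyde | COCOc1cc(Br)c(C=O)c(Br)c1OCOC
F7 | step 15 | 2-Ar-5-hydroxy-7-[(2-methylbut-3-yn-2-yl)oxy]-3-(oxan-2-yloxy)-2,3-dihydro-4H-chromen-4-one | O=C1c2c(O)cc(OC(C)(C)C#C)cc2OC(c2c(CC=C(C)C)cc(OCOC)c(OCOC)c2CC=C(C)C)C1OC1CCCCO1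
F8 | step 15 | 2-Ar-5-hydroxy-7-[(2-methylbut-3-en-2-yl)oxy]-3-(oxan-2-yloxy)-2,3-dihydro-4H-chromen-4-one | O=C1c2c(O)cc(OC(C)(C)C=C)cc2OC(c2c(CC=C(C)C)cc(OCOC)c(OCOC)c2CC=C(C)C)C1OC1CCCCO1
F9 | step 15 | 2-Ar-5,7-dihydroxy-8-(3-methylbut-2-en-1-yl)-3-(oxan-2-yloxy)-2,3-dihydro-4H-chromen-4-one | O=C1c2c(O)cc(O)c(CC=C(C)C)c2OC(c2c(CC=C(C)C)cc(OCOC)c(OCOC)c2CC=C(C)C)C1OC1CCCCO1
F0 | step 18 | none | none
A1 | alternative 1 | 3',4'-bis-O-TBS-3,5,7-tri-O-MOM petalostemumol G | CC(C)=CCc1cc(O[Si](C)(C)C(C)(C)C)c(O[Si](C)(C)C(C)(C)C)c(CC=C(C)C)c1-c1oc2c(CC=C(C)C)c(OCOC)cc(OCOC)c2c(=O)c1OCOC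
A2 | alternative 1 | 3,5,7-tris(methoxymethoxy)-2-(5-methylhex-4-en-1-yn-1-yl)-8-(3-methylbut-2-en-1-yl)-4H-chromen-4-one | CC(C)=CCC#Cc1oc2c(CC=C(C)C)c(OCOC)cc(OCOC)c2c(=O)c1OCOC
A3 | alternative 1 | (3Z)-2,3-bis(tert-butyldimethylsilyloxy)-7-methylocta-1,3,6-triene | C=C(O[Si](C)(C)C(C)(C)C)/C(O[Si](C)(C)C(C)(C)C)=C/CC=C(C)C
A4 | alternative 2 | 3,7,4'-tri-O-MOM petalostemumol G | CC(C)=CCc1cc(OCOC)c(O)c(CC=C(C)C)c1-c1oc2c(CC=C(C)C)c(OCOC)cc(O)c2c(=O)c1OCOC
A5 | alternative 2 | 3,7,4'-tri-O-MOM-5,3'-bis-O-prenyl-2'-prenylquercetin | CC(C)=CCOc1c(OCOC)ccc(-c2oc3cc(OCOC)cc(OCC=C(C)C)c3c(=O)c2OCOC)c1CC=C(C)C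
A6 | alternative 2 | quercetin | O=c1c(O)c(-c2ccc(O)c(O)c2)oc2cc(O)cc(O)c12
A7 | alternative 3 | 3-deoxy-5,7,3',4'-tetra-O-MOM petalostemumol G (flavone) | CC(C)=CCc1cc(OCOC)c(OCOC)c(CC=C(C)C)c1-c1cc(=O)c2c(OCOC)cc(OCOC)c(CC=C(C)C)c2o1
A8 | alternative 3 | methyl (2Z)-3-Ar-3-[2-iodo-3,5-bis(methoxymethoxy)-6-(3-methylbut-2-en-1-yl)phenoxy]prop-2-enoate | COC(=O)/C=C(\Oc1c(I)c(OCOC)cc(OCOC)c1CC=C(C)C)c1c(CC=C(C)C)cc(OCOC)c(OCOC)c1CC=C(C)C
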